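The data are simulated with made-up constants; the scatter is artificial.

1.52 M of solid substrate has left the solid by 60.0 min in the north-west run, and from that reading I reckon the flask. Solid substrate dissolves to starting material; reagent turns this into first product, then bis adduct, and bis adduct with starting material gives side product.

| flask | solid substrate | reagent | remark | time |
|---|---|---|---|---|
| west | 1.3 M | 1.8 M | run made earlier |  |
| north-west | 3 M | 1.8 M | run made earlier |  |
| flask | 2.0 M | 1.80 M |  | 1.0 h |

| run | time / min | solid substrate / % | first product / % |
|---|---|---|---|
| west | 6.00 | 71.0 | 10.8 |
| west | 10.0 | 59.2 | 15.2 |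
| west | 15.0 | 45.9 | 18.2 |
| west | 25.0 | 23.2 | 21.0 |
| west | 40.0 | 0.7 | 23.2 |
| west | 80.0 | 0 | 21.0 |
| north-west | 12.0 | 79.8 | 8.0 |
| north-west | 25.0 | 67.3 | 9.4 |
| north-west | 40.0 | 57.0 | 9.7 |
| north-west | 50.0 | 53.0 | 11.0 |
| north-west | 60.0 | 49.5 | 10.6 |
| north-west | 80.0 | 44.8 | 10.9 |

(scatter of a reading: 0.5 percentage points)

- a species is counted by the solid substrate in it: one side product counts as two
- given per volume of solution although it is solid: solid substrate
- reactions considered so far: starting material + reagent -> first product; reagent + first product -> bis adduct; starting material + bis adduct -> side product; solid substrate <-> starting material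
- at the start none of the solid substrate is in solution

- amount of solid substrate at 1.0 h, in percent of the solid substrate charged (only what is still solid)
- amount of first product at 1.0 h, in percent of the solid substrate charged
- amount of bis adduct at 1.0 h, in percent of the solid substrate charged

I call W(t) the dissolved amount, the molar amount of solid substrate that has left the solid by time t, that is, charge times fraction no longer solid. The two runs differ in charge, yet their W agrees:

at 25.0 min: W = 0.998 M (west), 0.981 M (north-west)

at 40.0 min: W = 1.29 M (west), 1.29 M (north-west)

So I read dissolving as zero order in the solid charged, while solid stands. In the north-west run the curve averages 0.0505 M min⁻¹ up to 12.0 min and bends without a sharp knee to 0.0113 M min⁻¹ between 40.0 min and 60.0 min. Its ceiling is the charge: the west run reads 0.7 % solid at 40.0 min. The flask's charge of 2.0 M stays above W at 1.0 h, so the curve still holds there: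

solid left = (charge − W) / charge = 24.2 %

The forecast gives 24 % (20 % to 28 %) solid substrate, 15.5 % (13.5 % to 18 %) first product and 12 % (5 % to 20 %) bis adduct. Of the last it says: “This is the least certain number”.

    starting material + reagent → first product (k = 0.00240 M⁻¹ s⁻¹)
    reagent + first product → bis adduct (k = 0.00160 M⁻¹ s⁻¹)
    starting material + bis adduct → side product (k = 7.60 × 10⁻⁴ M⁻¹ s⁻¹)
    solid substrate ⇌ starting material, rate k4*(cs4 - [starting material]) while solid is left; crystals form when [starting material] > cs4 (solubility = 0.270 M, k = 0.00750 s⁻¹)

The flask gives 24.6 % solid substrate against my 24.2 %, 15.9 % first product, and 23.9 % bis adduct against the forecast's 12 %. At 1.0 h it holds starting material A at 12.6 % of the solid charged and reagent R at 3.6 % of its own charge. With side product counted as two, the reagent balance gives bis adduct as reagent charge − W + A − R, all in molar terms; with the north-west W this is 23.5 % of the solid charged. The same flask read at 25 min, with the north-west W, should keep 50.9 % solid; it keeps 50.1 %.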